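**Retrosynthetic overview**

1. 2-Bromopyrimidin-4-amine 1 is converted, through its iodonium tosylate 2, into the C5 aryl(mesityl)iodonium triflate 3. C5 is the α-carbon of the 4-amino amidine and is nucleophilic in the parent ring; in 3 it reacts as a cation (an aza-enolonium equivalent).
2. Key disconnection: iodonium 3 + hydroxyindole 4 ⇐ target 5, cut at the pyrimidine C5–indole C3 bond. Both carbons are nucleophilic in their parent rings, so one of them (C5) is polarity-reversed.
3. Ring order: no ring is built. Pyrimidine and indole are bought intact with both bromines, the amine and the phenol in place, and no protecting group is used.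

Assumption: the target has no stereocentre and no configurationally stable axis, so no stereocontrol is needed; 1 and 4 are taken as catalogue building blocks.

**Route**

Step 1
Reactants: 1 2-bromopyrimidin-4-amine
Product: 3 (4-amino-2-bromopyrimidin-5-yl)(mesityl)iodonium triflate, via iodonium tosylate 2 (not isolated)
Conditions: MesI(OAc)2 (1.1 equiv), TsOH·H2O (1.1 equiv), (CF3)2CHOH, rt, 15 min; add 1, 0 °C to rt, dark; then satd aq NaOTf, CH2Cl2, rt
Reagents that add atoms: iodomesitylene diacetate MesI(OAc)2, CC(=O)OI(OC(C)=O)c1c(C)cc(C)cc1C; sodium triflate NaOTf, [Na+].[O-]S(=O)(=O)C(F)(F)F; p-toluenesulfonic acid monohydrate TsOH·H2O, Cc1ccc(S(=O)(=O)O)cc1.O (its tosylate is held by 2 only, not by 3)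
Why: Fluoroalcohol-promoted SEAr C–H iodanation (Koser-type condensation of an electron-rich heteroarene with ArI(OH)OTs, a known reaction type for uracils, pyrroles and thiophenes): MesI(OH)OTs formed in the flask attacks the only enamine-like carbon of 1, C5 (the site where NIS and NBS halogenate 4-aminopyrimidines), while (CF3)2CHOH hydrogen-bonds to the amine and ring nitrogens to disfavour N-ligation, and the NaOTf wash swaps tosylate for the weakly coordinating triflate that copper catalysis prefers.

Step 2
Reactants: 3 (4-amino-2-bromopyrimidin-5-yl)(mesityl)iodonium triflate (1.2 equiv); 4 6-bromo-1H-indol-4-ol (1.0 equiv)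
Product: 5 3-(4-amino-2-bromopyrimidin-5-yl)-6-bromo-1H-indol-4-ol
Conditions: Cu(MeCN)4PF6 (10 mol %), 2,6-di-tert-butylpyridine (1.2 equiv), degassed ClCH2CH2Cl, 40 °C, Ar, dark
Reagents that add atoms: none
Why: Proposed new method: 3 serves as an aza-enolonium (amidine α-cation) equivalent, so two carbons that are both nucleophilic in their parent rings can be joined; monovalent copper inserts into the less hindered pyrimidinyl–iodine bond (mesityl is the non-transferred dummy and leaves as iodomesitylene), the resulting pyrimidin-5-yl trivalent-copper electrophile is attacked by indole C3 (C5 and C7 are each flanked by bromine), and deprotonation followed by C–C reductive elimination gives 5, while the hindered base cannot form the phenoxide or amide needed for O- or N-arylation and the monovalent copper source under argon avoids oxidising the hydroxyindole; the closest known reaction type is the copper-catalysed C3–H arylation of free (NH)-indoles with diaryliodonium triflates (Gaunt-type arylation), not yet shown for an aminopyrimidinyl group or a free 4-hydroxyindole.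

**Compound list**

1 | 2-bromopyrimidin-4-amine | Nc1ccnc(Br)n1 | starting material
2 | (4-amino-2-bromopyrimidin-5-yl)(2,4,6-trimethylphenyl)iodonium 4-methylbenzenesulfonate | Cc1cc(C)c([I+]c2cnc(Br)nc2N)c(C)c1.Cc1ccc(S(=O)(=O)[O-])cc1 | intermediate (not isolated)
3 | (4-amino-2-bromopyrimidin-5-yl)(2,4,6-trimethylphenyl)iodonium trifluoromethanesulfonate | Cc1cc(C)c([I+]c2cnc(Br)nc2N)c(C)c1.[O-]S(=O)(=O)C(F)(F)F | intermediate
4 | 6-bromo-1H-indol-4-ol | Oc1cc(Br)cc2[nH]ccc12 | starting material
5 | 3-(4-amino-2-bromopyrimidin-5-yl)-6-bromo-1H-indol-4-ol (achiral) | Nc1nc(Br)ncc1-c1c[nH]c2cc(Br)cc(O)c12 | target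

**Step count and risks**

Total steps: 2. Longest linear sequence: 2 (1 → 3 → 5; indole 4 enters in step 2).

The route has only two steps, so both are ranked and there is no third.

Most likely to fail, step 2: the free 4-hydroxyindole may be oxidised, O-arylated or bound to copper before C3 is arylated. The fallback sets out from 3 and comes back at 5. It masks the phenol as a methyl ether and unmasks it at the end. Iodonium 3 is coupled with commercial 6-bromo-4-methoxy-1H-indole F1 under Cu(MeCN)4PF6 and 2,6-di-tert-butylpyridine in ClCH2CH2Cl at 40 °C to give 2-bromo-5-(6-bromo-4-methoxy-1H-indol-3-yl)pyrimidin-4-amine F2. The ether is then cleaved with BBr3 (5 equiv, CH2Cl2, −78 °C to rt; MeOH, then aq NaHCO3) to give 5. Any bromide attack at pyrimidine C2 under these conditions is degenerate, so the C2–Br is preserved.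

Second, step 1: the trivalent iodine reagent may ligate or oxidise the free NH2 instead of attacking C5. The fallback sets out from 1 and comes back at 3. It installs iodine first in its monovalent form and oxidises afterwards. NIS in DMF at rt to 50 °C gives 2-bromo-5-iodopyrimidin-4-amine F3. One-pot oxidation and arylation of F3 with mCPBA, TfOH (3 equiv, which also protects the ring nitrogens and the amine as the salt) and mesitylene in CH2Cl2 at 0 °C to rt then gives triflate 3 directly.

**Further compounds**

F1 | step 2 | 6-bromo-4-methoxy-1H-indole | COc1cc(Br)cc2[nH]ccc12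
F2 | step 2 | 2-bromo-5-(6-bromo-4-methoxy-1H-indol-3-yl)pyrimidin-4-amine | COc1cc(Br)cc2[nH]cc(-c3cnc(Br)nc3N)c12
F3 | step 1 | 2-bromo-5-iodopyrimidin-4-amine | Nc1nc(Br)ncc1I
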